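**Plan**
- Retrosynthesis: the N‑methoxy‑4‑pyridone is traced back through N–OMe, N–O, the C4 benzyl ether, the C3 methyl ether and the C2 CH2OH (carried as an ester) to a 3‑hydroxy‑4‑benzyloxypyridine‑2‑carboxylate. Its pyridine ring is then cut at C4a–C8a and C3–C4.
- Enabling feature: the pyridine ring N1–C2–C3–C4–C4a–C8a carries oxygen on both C3 and C4 and a carbon on C2, and is fused at C4a–C8a to the carbocycle C4a–C5–C6–C7–C8–C8a. N1, C2, C3 with its oxygen and C8a can therefore come from a 5‑ethoxyoxazole, and C4 with its oxygen plus C4a from a benzyl enol ether tethered through C5–C8.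
- The C2 carbon is kept at the ester level (from aminomalonate). This makes the alkoxyoxazole robust and turns it into the electron‑poor partner for the electron‑rich enol ether.
- Forward: C5 stereocentre first, then chain extension to the C8a acid, oxazole formation and enol ether installation. The carbocycle and the pyridine ring then arise together in one intramolecular cycloaddition–aromatization, and five functional‑group steps finish the target.
- Stereochemistry: the only stereocentre, C5 (R), comes from allylation of the decanoyl imide of (S)‑4‑benzyloxazolidin‑2‑one and is a spectator afterwards.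

Key step: step 11

Remark: the alkoxymethylenation in step 10 is expected to give both enol ether geometries; C4 and C4a become sp2 in step 11, so both converge on 18, and 16 is written as its E isomer and used without separation.
Remark: 22 is written as the N‑hydroxy‑4‑pyridone tautomer of the 4‑hydroxypyridine N‑oxide.

**Step 1**
Reactants: 1 (S)-4-benzyloxazolidin-2-one; 2 decanoyl chloride
Product: 3 (4S)-4-benzyl-3-decanoyl-1,3-oxazolidin-2-one
Conditions: Et3N, DMAP (cat.), CH2Cl2, 0 °C → rt
Reagents that add atoms: none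
Why: DMAP‑catalysed N‑acylation of the oxazolidinone by the acid chloride is a standard imide formation and installs the auxiliary for the alkylation.

**Step 2**
Reactants: 3 (4S)-4-benzyl-3-decanoyl-1,3-oxazolidin-2-one
Product: 5 (4S)-4-benzyl-3-[(2R)-2-(prop-2-en-1-yl)decanoyl]-1,3-oxazolidin-2-one, via sodium Z-enolate 4 (not isolated)
Conditions: NaN(SiMe3)2, THF, −78 °C; allyl bromide, −78 → −40 °C
Reagents that add atoms: allyl bromide, C=CCBr
Why: In this oxazolidinone‑auxiliary (Evans‑type) asymmetric alkylation the chelated Z‑enolate is attacked by the allyl halide on the face opposite the benzyl group of the auxiliary, which sets the future C5 as R.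

**Step 3**
Reactants: 5 (4S)-4-benzyl-3-[(2R)-2-(prop-2-en-1-yl)decanoyl]-1,3-oxazolidin-2-one
Product: 6 benzyl (2E,5R)-5-{[(4S)-4-benzyl-2-oxo-1,3-oxazolidin-3-yl]carbonyl}tridec-2-enoate
Conditions: benzyl acrylate (3 equiv), second-generation Grubbs catalyst (H2IMes)(PCy3)Cl2Ru=CHPh (5 mol%), CH2Cl2, 40 °C
Reagents that add atoms: benzyl acrylate, C=CC(=O)OCc1ccccc1
Why: Olefin cross‑metathesis of a terminal alkene with an acrylate, which homodimerizes only slowly, should give the E‑enoate selectively and adds the carbons that become C8 and C8a.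

**Step 4**
Reactants: 6 benzyl (2E,5R)-5-{[(4S)-4-benzyl-2-oxo-1,3-oxazolidin-3-yl]carbonyl}tridec-2-enoate
Product: 7 (5R)-5-{[(4S)-4-benzyl-2-oxo-1,3-oxazolidin-3-yl]carbonyl}tridecanoic acid
Conditions: H2 (1 atm), Pd/C, EtOAc, rt
Reagents that add atoms: none
Why: Catalytic hydrogenation saturates the enoate and hydrogenolyses the benzyl ester in one operation, while the imide and its C‑benzyl group are inert.

**Step 5**
Reactants: 7 (5R)-5-{[(4S)-4-benzyl-2-oxo-1,3-oxazolidin-3-yl]carbonyl}tridecanoic acid; 8 diethyl aminomalonate hydrochloride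
Product: 9 diethyl 2-[(5R)-5-{[(4S)-4-benzyl-2-oxo-1,3-oxazolidin-3-yl]carbonyl}tridecanamido]propanedioate
Conditions: EDC·HCl, HOBt, iPr2NEt, CH2Cl2, 0 °C → rt
Reagents that add atoms: none
Why: Carbodiimide/HOBt amide coupling of a free acid with the weakly basic aminomalonate is routine and should leave the hindered α‑branched imide untouched.

**Step 6**
Reactants: 9 diethyl 2-[(5R)-5-{[(4S)-4-benzyl-2-oxo-1,3-oxazolidin-3-yl]carbonyl}tridecanamido]propanedioate
Product: 10 ethyl 2-[(4R)-4-{[(4S)-4-benzyl-2-oxo-1,3-oxazolidin-3-yl]carbonyl}dodecyl]-5-ethoxy-1,3-oxazole-4-carboxylate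
Conditions: PPh3, I2, Et3N, CH2Cl2, 0 °C → rt
Reagents that add atoms: none
Why: Robinson–Gabriel‑type cyclodehydration of an acylaminomalonate under Appel‑type activation is an established entry to ethyl 5‑ethoxyoxazole‑4‑carboxylates, and the imide keeps the other chain terminus masked from the phosphonium reagent.

**Step 7**
Reactants: 10 ethyl 2-[(4R)-4-{[(4S)-4-benzyl-2-oxo-1,3-oxazolidin-3-yl]carbonyl}dodecyl]-5-ethoxy-1,3-oxazole-4-carboxylate
Product: 11 ethyl 5-ethoxy-2-[(4R)-4-(hydroxymethyl)dodecyl]-1,3-oxazole-4-carboxylate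
Conditions: NaBH4, THF/H2O (4:1), 0 °C → rt
Reagents that add atoms: none
Why: Borohydride in wet THF cleaves N‑acyloxazolidinones reductively to primary alcohols without epimerization and does not reduce ordinary esters, the oxazole ester being further deactivated as a vinylogous carbonate.

**Step 8**
Reactants: 11 ethyl 5-ethoxy-2-[(4R)-4-(hydroxymethyl)dodecyl]-1,3-oxazole-4-carboxylate
Product: 12 ethyl 5-ethoxy-2-[(4R)-4-formyldodecyl]-1,3-oxazole-4-carboxylate
Conditions: Dess–Martin periodinane, NaHCO3, CH2Cl2, 0 °C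
Reagents that add atoms: none
Why: Buffered Dess–Martin oxidation should give the α‑branched aldehyde under near‑neutral, non‑epimerizing conditions, and the aldehyde is used at once.

**Step 9**
Reactants: 13 benzyl chloromethyl ether
Product: 14 [(benzyloxy)methyl]triphenylphosphonium chloride
Conditions: PPh3, toluene, rt → 50 °C
Reagents that add atoms: triphenylphosphine, c1ccc(cc1)P(c1ccccc1)c1ccccc1
Why: SN2 quaternization of triphenylphosphine by the reactive α‑chloro ether gives the alkoxymethyl phosphonium salt.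

**Step 10**
Reactants: 12 ethyl 5-ethoxy-2-[(4R)-4-formyldodecyl]-1,3-oxazole-4-carboxylate; 14 [(benzyloxy)methyl]triphenylphosphonium chloride
Product: 16 ethyl 2-[(4R,5E)-6-(benzyloxy)-4-octylhex-5-en-1-yl]-5-ethoxy-1,3-oxazole-4-carboxylate, via benzyloxymethylene ylide 15 (not isolated)
Conditions: 14, KN(SiMe3)2, THF, −78 → 0 °C; then 12, −78 °C → rt
Reagents that add atoms: none
Why: Wittig alkoxymethylenation with the preformed ylide at low temperature should convert the aldehyde into the benzyl enol ether while the α‑stereocentre sees base only briefly and the ester is inert to the ylide.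

**Step 11**
Reactants: 16 ethyl 2-[(4R,5E)-6-(benzyloxy)-4-octylhex-5-en-1-yl]-5-ethoxy-1,3-oxazole-4-carboxylate
Product: 18 ethyl (5R)-4-(benzyloxy)-3-hydroxy-5-octyl-5,6,7,8-tetrahydroquinoline-2-carboxylate, via oxygen-bridged cycloadduct 17 (not isolated)
Conditions: 1,2-dichlorobenzene (0.01 M, degassed), 180 °C
Reagents that add atoms: none
Why: On heating, the oxazole reacts as a 2‑azadiene across its C2 and C5 with the tethered enol ether in an intramolecular [4+2] cycloaddition to the oxygen‑bridged adduct 17; the bridge then opens at C8a–O with loss of the C4a proton, the C3 hemiketal so formed expels ethanol, and the pyridin‑3(4H)‑one tautomerizes through its C4–H to the 3‑hydroxypyridine. The closest known reaction type is the intramolecular oxazole–olefin Diels–Alder (Kondrat'eva) pyridine synthesis, in which 5‑alkoxyoxazoles end as 3‑hydroxypyridines, and the pairing of an ester‑bearing azadiene with a tethered benzyl enol ether follows the inverse‑electron‑demand pattern known for ester‑substituted 1,3,4‑oxadiazoles. The carbocycle closes through the C4a–C8a bond as the six‑membered ring of a cycloaddition with a four‑atom tether (C5–C8), and the pyridine ring closes through the C3–C4 bond of the same cycloaddition. No stereocentre is created in 18, because the four sp3 centres of 17 are erased on aromatization, and C5, set in step 2, is not acidic in any intermediate and should stay R. Regiochemistry is fixed by the tether and agrees with the polarity of both partners (nucleophilic enol ether β‑carbon to the electrophilic oxazole C2), while the ester lowers the azadiene LUMO towards the electron‑rich alkene. Ethanol and not benzyl alcohol is lost because only the ethoxy group sits on the ketal carbon C3 beside the bridging oxygen, whereas C4 gives up its hydrogen and keeps the benzyloxy group.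

**Step 12**
Reactants: 18 ethyl (5R)-4-(benzyloxy)-3-hydroxy-5-octyl-5,6,7,8-tetrahydroquinoline-2-carboxylate
Product: 19 ethyl (5R)-4-(benzyloxy)-3-methoxy-5-octyl-5,6,7,8-tetrahydroquinoline-2-carboxylate
Conditions: MeI, K2CO3, DMF, rt
Reagents that add atoms: iodomethane, CI
Why: Williamson O‑methylation of the acidic 3‑hydroxypicolinate OH should be clean because N‑methylation is blocked by the flanking C2 ester and C8a alkyl groups.

**Step 13**
Reactants: 19 ethyl (5R)-4-(benzyloxy)-3-methoxy-5-octyl-5,6,7,8-tetrahydroquinoline-2-carboxylate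
Product: 20 [(5R)-4-(benzyloxy)-3-methoxy-5-octyl-5,6,7,8-tetrahydroquinolin-2-yl]methanol
Conditions: LiBH4, THF, 0 °C → rt
Reagents that add atoms: none
Why: Borohydride reduction of a pyridine‑2‑carboxylate, activated by the ring nitrogen, gives the primary alcohol and leaves the benzyl and methyl ethers untouched.

**Step 14**
Reactants: 20 [(5R)-4-(benzyloxy)-3-methoxy-5-octyl-5,6,7,8-tetrahydroquinolin-2-yl]methanol
Product: 21 (5R)-4-(benzyloxy)-2-(hydroxymethyl)-3-methoxy-5-octyl-5,6,7,8-tetrahydroquinoline 1-oxide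
Conditions: mCPBA, NaHCO3, CH2Cl2, 0 °C → rt
Reagents that add atoms: mCPBA (3-chloroperoxybenzoic acid), OOC(=O)c1cccc(Cl)c1
Why: Peracid N‑oxidation of an electron‑rich alkoxypyridine is standard, and the primary alcohol and the ethers are inert to mCPBA.

**Step 15**
Reactants: 21 (5R)-4-(benzyloxy)-2-(hydroxymethyl)-3-methoxy-5-octyl-5,6,7,8-tetrahydroquinoline 1-oxide
Product: 22 (5R)-1-hydroxy-2-(hydroxymethyl)-3-methoxy-5-octyl-5,6,7,8-tetrahydroquinolin-4(1H)-one
Conditions: H2 (1 atm), Pd/C, EtOH, rt, stopped after one equivalent of H2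
Reagents that add atoms: none
Why: Hydrogenolysis of the O‑benzyl bond of a 4‑benzyloxypyridine N‑oxide is faster than N–O reduction and gives the 4‑hydroxypyridine N‑oxide, which sits as its N‑hydroxy‑4‑pyridone tautomer.

**Step 16**
Reactants: 22 (5R)-1-hydroxy-2-(hydroxymethyl)-3-methoxy-5-octyl-5,6,7,8-tetrahydroquinolin-4(1H)-one
Product: 23 (5R)-2-(hydroxymethyl)-1,3-dimethoxy-5-octyl-5,6,7,8-tetrahydroquinolin-4(1H)-one
Conditions: MeI, K2CO3, DMF, 0 °C → rt
Reagents that add atoms: iodomethane, CI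
Why: Carbonate ionizes only the hydroxamic‑acid‑like N–OH, whose anion is expected to be methylated on the nitrogen‑bound oxygen to the N‑methoxy‑4‑pyridone, while the primary alcohol stays un‑ionized.

**Compound list**
1 | (S)-4-benzyloxazolidin-2-one | O=C1N[C@@H](Cc2ccccc2)CO1 | starting material
2 | decanoyl chloride | CCCCCCCCCC(=O)Cl | starting material
3 | (4S)-4-benzyl-3-decanoyl-1,3-oxazolidin-2-one | CCCCCCCCCC(=O)N1C(=O)OC[C@@H]1Cc1ccccc1 | intermediate
4 | sodium (1Z)-1-[(4S)-4-benzyl-2-oxo-1,3-oxazolidin-3-yl]dec-1-en-1-olate (sodium Z-enolate of 3) | CCCCCCCC/C=C(\[O-])N1C(=O)OC[C@@H]1Cc1ccccc1.[Na+] | intermediate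
5 | (4S)-4-benzyl-3-[(2R)-2-(prop-2-en-1-yl)decanoyl]-1,3-oxazolidin-2-one | CCCCCCCC[C@@H](C(=O)N1C(=O)OC[C@@H]1Cc1ccccc1)CC=C | intermediate
6 | benzyl (2E,5R)-5-{[(4S)-4-benzyl-2-oxo-1,3-oxazolidin-3-yl]carbonyl}tridec-2-enoate | CCCCCCCC[C@@H](C(=O)N1C(=O)OC[C@@H]1Cc1ccccc1)C/C=C/C(=O)OCc1ccccc1 | intermediate
7 | (5R)-5-{[(4S)-4-benzyl-2-oxo-1,3-oxazolidin-3-yl]carbonyl}tridecanoic acid | CCCCCCCC[C@@H](C(=O)N1C(=O)OC[C@@H]1Cc1ccccc1)CCCC(=O)O | intermediate
8 | diethyl aminomalonate hydrochloride | Cl.CCOC(=O)C(N)C(=O)OCC | starting material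
9 | diethyl 2-[(5R)-5-{[(4S)-4-benzyl-2-oxo-1,3-oxazolidin-3-yl]carbonyl}tridecanamido]propanedioate | CCCCCCCC[C@@H](C(=O)N1C(=O)OC[C@@H]1Cc1ccccc1)CCCC(=O)NC(C(=O)OCC)C(=O)OCC | intermediate
10 | ethyl 2-[(4R)-4-{[(4S)-4-benzyl-2-oxo-1,3-oxazolidin-3-yl]carbonyl}dodecyl]-5-ethoxy-1,3-oxazole-4-carboxylate | CCCCCCCC[C@@H](C(=O)N1C(=O)OC[C@@H]1Cc1ccccc1)CCCc1nc(C(=O)OCC)c(OCC)o1 | intermediate
11 | ethyl 5-ethoxy-2-[(4R)-4-(hydroxymethyl)dodecyl]-1,3-oxazole-4-carboxylate | CCCCCCCC[C@@H](CO)CCCc1nc(C(=O)OCC)c(OCC)o1 | intermediate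
12 | ethyl 5-ethoxy-2-[(4R)-4-formyldodecyl]-1,3-oxazole-4-carboxylate | CCCCCCCC[C@@H](C=O)CCCc1nc(C(=O)OCC)c(OCC)o1 | intermediate
13 | benzyl chloromethyl ether | ClCOCc1ccccc1 | starting material
14 | [(benzyloxy)methyl]triphenylphosphonium chloride | [Cl-].c1ccc(cc1)COC[P+](c1ccccc1)(c1ccccc1)c1ccccc1 | intermediate
15 | [(benzyloxy)methylidene]triphenylphosphorane (benzyloxymethylene ylide) | C(OCc1ccccc1)=P(c1ccccc1)(c1ccccc1)c1ccccc1 | intermediate
16 | ethyl 2-[(4R,5E)-6-(benzyloxy)-4-octylhex-5-en-1-yl]-5-ethoxy-1,3-oxazole-4-carboxylate | CCCCCCCC[C@@H](/C=C/OCc1ccccc1)CCCc1nc(C(=O)OCC)c(OCC)o1 | intermediate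
17 | ethyl (5R)-4-(benzyloxy)-3-ethoxy-5-octyl-3,4,4a,5,6,7,8,8a-octahydro-3,8a-epoxyquinoline-2-carboxylate (oxygen-bridged cycloadduct; configurations at C3, C4, C4a and C8a not defined) | CCCCCCCC[C@@H]1CCCC23OC(OCC)(C(C(=O)OCC)=N2)C(OCc2ccccc2)C13 | intermediate
18 | ethyl (5R)-4-(benzyloxy)-3-hydroxy-5-octyl-5,6,7,8-tetrahydroquinoline-2-carboxylate | CCCCCCCC[C@@H]1CCCc2nc(C(=O)OCC)c(O)c(OCc3ccccc3)c21 | intermediate
19 | ethyl (5R)-4-(benzyloxy)-3-methoxy-5-octyl-5,6,7,8-tetrahydroquinoline-2-carboxylate | CCCCCCCC[C@@H]1CCCc2nc(C(=O)OCC)c(OC)c(OCc3ccccc3)c21 | intermediate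
20 | [(5R)-4-(benzyloxy)-3-methoxy-5-octyl-5,6,7,8-tetrahydroquinolin-2-yl]methanol | CCCCCCCC[C@@H]1CCCc2nc(CO)c(OC)c(OCc3ccccc3)c21 | intermediate
21 | (5R)-4-(benzyloxy)-2-(hydroxymethyl)-3-methoxy-5-octyl-5,6,7,8-tetrahydroquinoline 1-oxide | CCCCCCCC[C@@H]1CCCc2c1c(OCc1ccccc1)c(OC)c(CO)[n+]2[O-] | intermediate
22 | (5R)-1-hydroxy-2-(hydroxymethyl)-3-methoxy-5-octyl-5,6,7,8-tetrahydroquinolin-4(1H)-one | CCCCCCCC[C@@H]1CCCc2c1c(=O)c(OC)c(CO)n2O | intermediate
23 | (5R)-2-(hydroxymethyl)-1,3-dimethoxy-5-octyl-5,6,7,8-tetrahydroquinolin-4(1H)-one | CCCCCCCC[C@@H]1CCCc2c1c(=O)c(OC)c(CO)n2OC | target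

**Step count**
Total: 16 steps. Longest linear sequence: 15 steps (steps 1–8 and 10–16); step 9 is a one‑step side branch.

**Steps most likely to fail**

Step 11. The push–pull oxazole may cycloadd too slowly, so that thermal breakdown of the enol ether or reversible ring‑opening of the 4‑acyloxazole takes over, or aromatization may proceed by loss of water instead of ethanol. The fallback changes the electronic type of the diene to the donor‑substituted 5‑ethoxy‑4‑alkyloxazole of the classical Kondrat'eva manifold. It sets out from 16: DIBAL‑H (CH2Cl2, −78 °C) would reduce the oxazole ester to {2-[(4R,5E)-6-(benzyloxy)-4-octylhex-5-en-1-yl]-5-ethoxy-1,3-oxazol-4-yl}methanol F1. TBSCl and imidazole (DMF) would then give 2-[(4R,5E)-6-(benzyloxy)-4-octylhex-5-en-1-yl]-4-{[(tert-butyldimethylsilyl)oxy]methyl}-5-ethoxy-1,3-oxazole F2. Heating F2 in 1,2‑dichlorobenzene should give (5R)-4-(benzyloxy)-2-{[(tert-butyldimethylsilyl)oxy]methyl}-5-octyl-5,6,7,8-tetrahydroquinolin-3-ol F3 by the same two bond formations. MeI/K2CO3 would give (5R)-4-(benzyloxy)-2-{[(tert-butyldimethylsilyl)oxy]methyl}-3-methoxy-5-octyl-5,6,7,8-tetrahydroquinoline F4, and Bu4NF (THF) would release alcohol 20, where the route is rejoined.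

Step 16. The ambident hydroxypyridone anion may be methylated on the C4 oxygen as well as on the N‑bound oxygen, and over‑reduction of the N–O bond in step 15 would cut the supply. The fallback fixes the methyl group on the N‑oxide oxygen before the C4 oxygen is unmasked. It sets out from 21: MeOTf (CH2Cl2, 0 °C) should give (5R)-4-(benzyloxy)-2-(hydroxymethyl)-1,3-dimethoxy-5-octyl-5,6,7,8-tetrahydroquinolin-1-ium trifluoromethanesulfonate F5. LiBr (acetone, rt → 40 °C) would then remove the benzyl group by halide attack at the benzylic carbon of the 4‑alkoxypyridinium, the known way from such salts to 4‑pyridones, and would give the target 23 directly, by‑passing step 15.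

Step 10. The basic ylide may epimerize the α‑branched aldehyde by enolization, and the unstable ylide may give incomplete olefination. The fallback avoids basic carbanion chemistry and gives a single alkene geometry. It sets out from 12: Takai iodo‑olefination (CrCl2, CHI3, THF, 0 °C) should give ethyl 5-ethoxy-2-[(4R,5E)-6-iodo-4-octylhex-5-en-1-yl]-1,3-oxazole-4-carboxylate F6. Copper‑catalysed C–O coupling of the vinyl iodide with benzyl alcohol (CuI, copper monoiodide; 3,4,7,8‑tetramethyl‑1,10‑phenanthroline; Cs2CO3; toluene, 80 °C), which proceeds with retention of alkene geometry, would then give 16, where the route is rejoined.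

**Further compounds**
F1 | step 11 | {2-[(4R,5E)-6-(benzyloxy)-4-octylhex-5-en-1-yl]-5-ethoxy-1,3-oxazol-4-yl}methanol | CCCCCCCC[C@@H](/C=C/OCc1ccccc1)CCCc1nc(CO)c(OCC)o1
F2 | step 11 | 2-[(4R,5E)-6-(benzyloxy)-4-octylhex-5-en-1-yl]-4-{[(tert-butyldimethylsilyl)oxy]methyl}-5-ethoxy-1,3-oxazole | CCCCCCCC[C@@H](/C=C/OCc1ccccc1)CCCc1nc(CO[Si](C)(C)C(C)(C)C)c(OCC)o1
F3 | step 11 | (5R)-4-(benzyloxy)-2-{[(tert-butyldimethylsilyl)oxy]methyl}-5-octyl-5,6,7,8-tetrahydroquinolin-3-ol | CCCCCCCC[C@@H]1CCCc2nc(CO[Si](C)(C)C(C)(C)C)c(O)c(OCc3ccccc3)c21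
F4 | step 11 | (5R)-4-(benzyloxy)-2-{[(tert-butyldimethylsilyl)oxy]methyl}-3-methoxy-5-octyl-5,6,7,8-tetrahydroquinoline | CCCCCCCC[C@@H]1CCCc2nc(CO[Si](C)(C)C(C)(C)C)c(OC)c(OCc3ccccc3)c21
F5 | step 16 | (5R)-4-(benzyloxy)-2-(hydroxymethyl)-1,3-dimethoxy-5-octyl-5,6,7,8-tetrahydroquinolin-1-ium trifluoromethanesulfonate | CCCCCCCC[C@@H]1CCCc2c1c(OCc1ccccc1)c(OC)c(CO)[n+]2OC.[O-]S(=O)(=O)C(F)(F)F
F6 | step 10 | ethyl 5-ethoxy-2-[(4R,5E)-6-iodo-4-octylhex-5-en-1-yl]-1,3-oxazole-4-carboxylate | CCCCCCCC[C@@H](/C=C/I)CCCc1nc(C(=O)OCC)c(OCC)o1
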